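The synthesis rests on cutting C5–C6 of the bicyclo[3.3.1]nonane, beside the bridging ketone C9. The precursor is a chroman-derived dienone in which C6 is bound to the oxygen of C9 instead of to C5. This temporary pyran ring allows the crowded C1–C8 bond to be made on an aromatic CH. It also steers the C1 prenyl group trans to the C7 prenyl group (endo series) and keeps C6 beside C5. In the key step iodide opens the vinylogous ester O–C9=C5–C4=O at C6, and the freed enolate closes ring B (C1, C9, C5, C6, C7, C8) at C5, setting C5. The step exploits the oxygen on C9, which lies between both bridgeheads.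

Key step: step 9

Remark on numbering: all compounds carry the atom numbers of the target. These are C1 prenyl bridgehead, C2–C4 enolised dione with the acyl group on C3, C5 methyl bridgehead, C6 CH2, C7 CH(prenyl), C8 CMe2 and C9 bridging ketone. Ring A is C1–C2–C3–C4–C5–C9 and comes from the arene. Ring B is C1–C9–C5–C6–C7–C8.
Remark on the chemistry: the enolised triketone tautomers interconvert rapidly, so the product of step 9 is drawn as the tautomer of the target SMILES. (S)-Lavandulol is not taken as commercial and is made in steps 1–3.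

Step 1
Reactants: 1 (S)-4-benzyl-2-oxazolidinone; 2 3-methylbut-2-enoyl chloride
Product: 3 (S)-4-benzyl-3-(3-methylbut-2-enoyl)oxazolidin-2-one
Conditions: n-BuLi, THF, −78 °C; then 2, −78 → 0 °C
Reagents that add atoms: 3-methylbut-2-enoyl chloride 2, CC(C)=CC(=O)Cl
Why: N-acylation of the lithiated oxazolidinone with an acid chloride is the standard entry to an Evans imide and touches no stereocenter.

Step 2
Reactants: 3 (S)-4-benzyl-3-(3-methylbut-2-enoyl)oxazolidin-2-one; 4 prenyl bromide
Product: 5 (S)-4-benzyl-3-[(S)-5-methyl-2-(prop-1-en-2-yl)hex-4-enoyl]oxazolidin-2-one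
Conditions: NaHMDS, THF, −78 °C; then 4, −78 °C, cold quench
Reagents that add atoms: prenyl bromide 4, CC(C)=CCBr
Why: Deconjugative Evans alkylation, in which the chelated Z-dienolate reacts at its α-carbon on the face away from the benzyl group, should set the (S) centre that becomes C7 and move the double bond into the isopropenyl group.

Step 3
Reactants: 5 (S)-4-benzyl-3-[(S)-5-methyl-2-(prop-1-en-2-yl)hex-4-enoyl]oxazolidin-2-one
Product: 6 (S)-lavandulol
Conditions: LiBH4, MeOH (1 equiv), Et2O, 0 °C
Reagents that add atoms: none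
Why: Reductive cleavage of the imide by LiBH4 should give the primary alcohol without touching the α-centre or either alkene.

Step 4
Reactants: 7 2-methylphloroglucinol; 8 isobutyryl chloride
Product: 9 2-methyl-1-(2,4,6-trihydroxy-3-methylphenyl)propan-1-one
Conditions: AlCl3, CH2Cl2/PhNO2, 0 → 45 °C
Reagents that add atoms: isobutyryl chloride 8, CC(C)C(=O)Cl
Why: Friedel–Crafts acylation takes place at one of the two equivalent free CH positions of the electron-rich arene, and the chelated ketone formed disfavours a second acylation.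

Step 5
Reactants: 9 2-methyl-1-(2,4,6-trihydroxy-3-methylphenyl)propan-1-one; 6 (S)-lavandulol
Product: 10 1-{2,6-dihydroxy-3-methyl-4-[(S)-lavandulyloxy]phenyl}-2-methylpropan-1-one
Conditions: PPh3, DIAD, THF, 0 °C → rt
Reagents that add atoms: none
Why: The Mitsunobu etherification should pick the only phenol not hydrogen-bonded to the ketone (para to the acyl group, the later oxygen on C9) and reacts at the primary carbon C6, so C7 is untouched.

Step 6
Reactants: 10 1-{2,6-dihydroxy-3-methyl-4-[(S)-lavandulyloxy]phenyl}-2-methylpropan-1-one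
Product: 11 1-[(3S)-5,7-dihydroxy-4,4,8-trimethyl-3-(3-methylbut-2-enyl)chroman-6-yl]-2-methylpropan-1-one
Conditions: Co(salen) cat. ([N,N'-bis(3,5-di-tert-butylsalicylidene)-1,2-cyclohexanediaminato]cobalt, divalent cobalt, 5 mol %), N-fluoro-2,4,6-trimethylpyridinium triflate, (Me2SiH)2O, PhCF3, rt
Reagents that add atoms: none
Why: In this Markovnikov hydroarylation by cobalt-hydride hydrogen-atom transfer and radical-polar crossover, the hydride should add to the less hindered 1,1-disubstituted alkene rather than the trisubstituted one, the tertiary C8 centre is captured by the only free ortho CH (C1) in a six-membered closure, and rearomatisation makes the crowded C1–C8 bond irreversible while C7 is untouched.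

Step 7
Reactants: 11 1-[(3S)-5,7-dihydroxy-4,4,8-trimethyl-3-(3-methylbut-2-enyl)chroman-6-yl]-2-methylpropan-1-one; 4 prenyl bromide
Product: 12 1-[(3S)-5-hydroxy-4,4,8-trimethyl-3-(3-methylbut-2-enyl)-7-(3-methylbut-2-enyloxy)chroman-6-yl]-2-methylpropan-1-one
Conditions: 4 (1.1 equiv), K2CO3, acetone, 56 °C
Reagents that add atoms: prenyl bromide 4, CC(C)=CCBr
Why: Williamson O-alkylation should occur at the hydroxyl on C4, which is flanked only by the methyl group, because the hydroxyl on C2 is shielded by the peri gem-dimethyl group at C8.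

Step 8
Reactants: 12 1-[(3S)-5-hydroxy-4,4,8-trimethyl-3-(3-methylbut-2-enyl)-7-(3-methylbut-2-enyloxy)chroman-6-yl]-2-methylpropan-1-one
Product: 14 (3S,4aS)-5-hydroxy-4,4,8-trimethyl-3,4a-bis(3-methylbut-2-enyl)-6-(2-methylpropanoyl)-2,3,4,4a-tetrahydro-7H-chromen-7-one, via ortho-dienone 13 (not isolated)
Conditions: Eu(fod)3 (tris(6,6,7,7,8,8,8-heptafluoro-2,2-dimethyloctane-3,5-dionato)europium, 10 mol %), PhCl, 85 °C
Reagents that add atoms: none
Why: In this domino aromatic Claisen–Cope (para-Claisen) rearrangement, known for prenyl ethers ortho to a chelating carbonyl, the prenyl group travels suprafacially from the oxygen on C4 by way of the methyl-bearing C5 to the para carbon C1, where it must take the axial site of the pyran ring and should therefore end up syn to H7 and trans to the equatorial C7 prenyl group (4aS), since the other face would give a 1,3-diaxial clash.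

Step 9
Reactants: 14 (3S,4aS)-5-hydroxy-4,4,8-trimethyl-3,4a-bis(3-methylbut-2-enyl)-6-(2-methylpropanoyl)-2,3,4,4a-tetrahydro-7H-chromen-7-one
Product: 16 (1R,5R,7R)-4-hydroxy-5,8,8-trimethyl-1,7-bis(3-methylbut-2-enyl)-3-(2-methylpropanoyl)bicyclo[3.3.1]non-3-ene-2,9-dione (target), via iodo enol 15 (not isolated)
Conditions: LiI (2 equiv), DMF, 110 °C, argon, dark
Reagents that add atoms: none
Why: Proposed new method: iodide attacks the primary carbon C6 of the vinylogous ester O–C9=C5–C4=O in an SN2 step and expels the vinylogous carboxylate, so the temporary pyran ring opens to the ω-iodo enolate 15, whose carbon C5 then displaces iodide and closes ring B. The closest known reaction types are the halide dealkylation of vinylogous esters (LiCl or LiI in a dipolar solvent), the LiI-promoted O-to-N alkyl shift of 2-alkoxypyridines and the intramolecular C-alkylation of cyclic 1,3-dicarbonyl enolates. Ring B closes in the 6-(enolendo)-exo-tet mode through a boat-like array with the C7 prenyl group pointing outward, C6 only swinging from the oxygen on C9 to the neighbouring C5. The new stereocenter C5 is fixed by the tether, because C6 hangs on the C8–C7 chain on one face of C1 and can reach C5 only from that face, which gives the cis-bridged (5R) centre while C1 and C7 are not touched. The step needs C- over O-alkylation and C5 over C3: alkylation at the oxygens on C9 or C2 only gives vinylogous esters that iodide reopens, the C5–C6 bond is not cleaved again, and C3 is the hindered central carbon of the chelated triketone, whose alkylation would destroy that chelate. LiI is regenerated, so the step is a net isomerisation.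

Compound list
1 | (S)-4-benzyl-2-oxazolidinone | O=C1N[C@@H](Cc2ccccc2)CO1 | starting material
2 | 3-methylbut-2-enoyl chloride | CC(C)=CC(=O)Cl | starting material
3 | (S)-4-benzyl-3-(3-methylbut-2-enoyl)oxazolidin-2-one | CC(C)=CC(=O)N1[C@@H](Cc2ccccc2)COC1=O | intermediate
4 | prenyl bromide | CC(C)=CCBr | starting material
5 | (S)-4-benzyl-3-[(S)-5-methyl-2-(prop-1-en-2-yl)hex-4-enoyl]oxazolidin-2-one | CC(C)=CC[C@@H](C(C)=C)C(=O)N1[C@@H](Cc2ccccc2)COC1=O | intermediate
6 | (S)-lavandulol, (S)-5-methyl-2-(prop-1-en-2-yl)hex-4-en-1-ol | CC(C)=CC[C@@H](C(C)=C)CO | intermediate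
7 | 2-methylphloroglucinol (2,4,6-trihydroxytoluene) | Cc1c(O)cc(O)cc1O | starting material
8 | isobutyryl chloride | CC(C)C(=O)Cl | starting material
9 | 2-methyl-1-(2,4,6-trihydroxy-3-methylphenyl)propan-1-one | CC(C)C(=O)c1c(O)cc(O)c(C)c1O | intermediate
10 | 1-{2,6-dihydroxy-3-methyl-4-[(S)-lavandulyloxy]phenyl}-2-methylpropan-1-one | CC(C)=CC[C@@H](C(C)=C)COc1cc(O)c(C(=O)C(C)C)c(O)c1C | intermediate
11 | 1-[(3S)-5,7-dihydroxy-4,4,8-trimethyl-3-(3-methylbut-2-enyl)chroman-6-yl]-2-methylpropan-1-one | CC(C)=CC[C@@H]1COc2c(C)c(O)c(C(=O)C(C)C)c(O)c2C1(C)C | intermediate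
12 | 7-O-prenyl ether of 11 (oxygen on C4) | CC(C)=CC[C@@H]1COc2c(C)c(OCC=C(C)C)c(C(=O)C(C)C)c(O)c2C1(C)C | intermediate
13 | ortho-dienone, (3S,8R)-5-hydroxy-4,4,8-trimethyl-8-(2-methylbut-3-en-2-yl)-3-(3-methylbut-2-enyl)-6-(2-methylpropanoyl)-3,4-dihydro-2H-chromen-7(8H)-one | CC(C)=CC[C@@H]1COC2=C(C(O)=C(C(=O)C(C)C)C(=O)[C@]2(C)C(C)(C)C=C)C1(C)C | intermediate
14 | (3S,4aS)-5-hydroxy-4,4,8-trimethyl-3,4a-bis(3-methylbut-2-enyl)-6-(2-methylpropanoyl)-2,3,4,4a-tetrahydro-7H-chromen-7-one | CC(C)=CC[C@@H]1COC2=C(C)C(=O)C(C(=O)C(C)C)=C(O)[C@]2(CC=C(C)C)C1(C)C | intermediate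
15 | iodo enol, 14 with the O–C6 bond replaced by O–H and C6–I (formed as its lithium enolate) | CC(C)=CC[C@H](CI)C(C)(C)[C@]1(CC=C(C)C)C(O)=C(C)C(=O)C(C(=O)C(C)C)=C1O | intermediate
16 | (1R,5R,7R)-4-hydroxy-5,8,8-trimethyl-1,7-bis(3-methylbut-2-enyl)-3-(2-methylpropanoyl)bicyclo[3.3.1]non-3-ene-2,9-dione | CC(C)=CC[C@@H]1C[C@@]2(C)C(=O)[C@](CC=C(C)C)(C(=O)C(C(=O)C(C)C)=C2O)C1(C)C | target

Total step count: 9. Longest linear sequence: 8 (steps 1, 2, 3, 5, 6, 7, 8, 9).

Steps most likely to fail

(1) Step 9, the labelled step. The SN2 opening at the β-branched C6 may be slower than thermal reversal of the Cope step, loss of HI from the iodide, or attack by C3.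
- Fallback: known chemistry that closes the same ring at a different bond, C1–C8, by a biomimetic cationic cyclisation. It sets out from 9 and 6 and comes back at 16.
- C-Prenylation of 9 at its free CH (4, aqueous KOH, 0 °C) gives the prenylated acylphloroglucinol F1.
- Alcohol 6 is converted into (S)-lavandulyl triflate F2 (Tf2O, 2,6-lutidine, CH2Cl2, −78 °C).
- Alkylative dearomatisation of F1 (LiHMDS, THF, 0 °C, then F2) at the methyl-bearing carbon gives the lavandulyl dienone F3. Its C5 epimer forms as well, because the face of attack is not controlled, so the epimers have to be separated.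
- HCO2H at rt protonates the isopropenyl group of F3, and C1 captures the C8 cation to give 16.

(2) Step 8. The rearrangement may stall at the ortho-dienone, the prenyl ether may ionise, or the Cope step may show poor facial selectivity.
- Fallback: the prenyl group is placed on C1 before the C1–C8 bond is made, and that bond is then formed with dearomatisation. It sets out from 9 and 6 and comes back at 14.
- 9 is C-prenylated as above to the prenylated acylphloroglucinol F1.
- Mitsunobu etherification of F1 with 6 gives the lavandulyl ether F4.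
- The cobalt-hydride conditions of step 6 close the tertiary C8 centre onto the prenyl-bearing ortho carbon, with loss of a phenol proton, to give 14.
- Closure onto the methyl-bearing ortho carbon competes, and that isomer has to be removed.

(3) Step 6. Hydrogen-atom transfer may also reach the trisubstituted alkene, the N–F salt may oxidise the free phenols, or the tertiary radical may simply be reduced.
- Fallback: the cation precursor is installed before the arene is present, and the ring is closed by a dehydrative Friedel–Crafts alkylation. It sets out from 6 and comes back at 11.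
- Mukaiyama hydration of 6 at the 1,1-disubstituted alkene (Co(acac)2, PhSiH3, O2, THF) gives the lavandulol hydrate F5.
- Mitsunobu etherification of 9 with the primary hydroxyl of F5 gives the hydroxy ether F6.
- Bi(OTf)3 (cat.), MeNO2, 0 °C ionises the tertiary alcohol, and the free ortho CH closes the chroman 11.

Further compounds
F1 | step 9 | 2-methyl-1-[2,4,6-trihydroxy-3-methyl-5-(3-methylbut-2-enyl)phenyl]propan-1-one | CC(C)C(=O)c1c(O)c(C)c(O)c(CC=C(C)C)c1O
F2 | step 9 | (S)-lavandulyl trifluoromethanesulfonate | CC(C)=CC[C@@H](C(C)=C)COS(=O)(=O)C(F)(F)F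
F3 | step 9 | lavandulyl dienone, 3,5-dihydroxy-6-methyl-6-[(R)-lavandulyl]-4-(3-methylbut-2-enyl)-2-(2-methylpropanoyl)cyclohexa-2,4-dienone with C5 configured as in the target | CC(C)=CC[C@@H](C(C)=C)C[C@@]1(C)C(O)=C(CC=C(C)C)C(O)=C(C(=O)C(C)C)C1=O
F4 | step 8 | 1-{2,6-dihydroxy-3-methyl-4-[(S)-lavandulyloxy]-5-(3-methylbut-2-enyl)phenyl}-2-methylpropan-1-one | CC(C)=CC[C@@H](C(C)=C)COc1c(C)c(O)c(C(=O)C(C)C)c(O)c1CC=C(C)C
F5 | step 6 | lavandulol hydrate, (R)-2-(2-hydroxypropan-2-yl)-5-methylhex-4-en-1-ol | CC(C)=CC[C@@H](C(C)(C)O)CO
F6 | step 6 | 1-{2,6-dihydroxy-4-[(R)-2-(2-hydroxypropan-2-yl)-5-methylhex-4-enyloxy]-3-methylphenyl}-2-methylpropan-1-one | CC(C)=CC[C@@H](C(C)(C)O)COc1cc(O)c(C(=O)C(C)C)c(O)c1C
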